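**Strategy**

Ring C of the target (O1–C2–C3–C4–C4a–C8a) is a benzo-fused 2,3-dihydro-4-pyranone whose O1–C8a=C4a–C4=O unit is a vinylogous ester. It is therefore cut as a dihydropyranone annulation: the C2–C3 bond by an aldol addition and the O1–C8a bond by displacement of a leaving group on ring A. In one operation, a catalytic enantioselective Mukaiyama aldol joins 3,4,5-trimethoxybenzaldehyde to the silyl enol ether of 6-fluoro-2,3,4-trimethoxyphenyl methyl ketone (a benzo-fused 1-alkoxy-3-silyloxybutadiene equivalent with fluoride at its terminus). Fluoride then turns the silyl aldolate into the alkoxide that closes ring C by SNAr, with C2 set as S.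

Key step: step 3

Remark: the sense of induction of the tryptophan-derived catalyst is assumed by analogy with simple aromatic aldehydes (enol silane to the Si face, S carbinol); if a first run shows the opposite sense, the catalyst from N-tosyl-(S)-tryptophan is used with no other change.

**Route**

Step 1
Reactants: 1 5-fluoro-1,2,3-trimethoxybenzene
Product: 2 1-(6-fluoro-2,3,4-trimethoxyphenyl)ethan-1-one
Conditions: Ac2O, Bi(OTf)3 (5 mol%), MeNO2, 50 °C
Reagents that add atoms: acetic anhydride CC(=O)OC(C)=O
Why: Friedel–Crafts acylation at the only free ring position (C4 and C6 are equivalent, each para to one methoxy group and ortho to another), and the catalytic triflate should avoid the ortho-demethylation that stoichiometric aluminium Lewis acids cause.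

Step 2
Reactants: 2 1-(6-fluoro-2,3,4-trimethoxyphenyl)ethan-1-one
Product: 3 trimethyl{[1-(6-fluoro-2,3,4-trimethoxyphenyl)ethenyl]oxy}silane
Conditions: Me3SiOTf, Et3N, CH2Cl2, 0 °C
Reagents that add atoms: trimethylsilyl triflate C[Si](C)(C)OS(=O)(=O)C(F)(F)F
Why: Soft enolisation and O-silylation of a methyl ketone with a single enolisable site should give the enol silane cleanly.

Step 3
Reactants: 3 trimethyl{[1-(6-fluoro-2,3,4-trimethoxyphenyl)ethenyl]oxy}silane and 4 3,4,5-trimethoxybenzaldehyde (1.1 equiv)
Product: 7 (2S)-5,6,7-trimethoxy-2-(3,4,5-trimethoxyphenyl)chroman-4-one, via silyl aldolate 5 (not isolated), via tetrabutylammonium alkoxide 6 (not isolated)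
Conditions: B-butyl oxazaborolidinone from N-tosyl-(R)-tryptophan and BuB(OH)2 (20 mol%), EtCN, −78 °C; then DMF, TBAT (30 mol%), −40 °C to rt; pH 7 phosphate buffer quench at 0 °C
Reagents that add atoms: none
Why: The boron Lewis acid activates the aldehyde and the enol silane adds to its Si face through an open transition state (Mukaiyama aldol, C2–C3 bond), silyl transfer giving 5; fluoride then removes the silyl group and alkoxide 6 attacks C8a, the fluorine-bearing carbon ortho to the ketone, by addition–elimination (SNAr, O1–C8a bond), the expelled fluoride carrying on the desilylation so that Me3SiF is the only by-product. The closest known reaction type is the oxazaborolidinone-catalysed Mukaiyama aldol–dihydropyranone annulation of 1-methoxy-3-silyloxybutadiene, here in benzo-fused form with fluoride as the terminal leaving group, joined to the known fluoride-mediated SNAr of silyl ethers on aryl fluorides activated by an ortho carbonyl group. Ring C closes in the 6-endo-trig mode with respect to the vinylogous acyl fluoride F–C8a=C4a–C4=O, through a Meisenheimer-type adduct that rearomatises by loss of fluoride. C2 is set in the aldol event by the catalyst, whose indole unit shields one face of the boron-bound aldehyde, and is not touched afterwards because the C2–O1 bond is never broken. The step needs ring closure to outrun retro-aldol and β-elimination of 6, which the base-free generation of the alkoxide at low temperature and the six-membered intramolecular closure favour, and it needs attack at C8a–F and not at C5–OMe, which the far better activating and leaving ability of fluorine secures.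

**Compound list**

1 | 5-fluoro-1,2,3-trimethoxybenzene | COc1cc(F)cc(OC)c1OC | starting material
2 | 1-(6-fluoro-2,3,4-trimethoxyphenyl)ethan-1-one | CC(=O)c1c(F)cc(OC)c(OC)c1OC | intermediate
3 | trimethyl{[1-(6-fluoro-2,3,4-trimethoxyphenyl)ethenyl]oxy}silane | C=C(O[Si](C)(C)C)c1c(F)cc(OC)c(OC)c1OC | intermediate
4 | 3,4,5-trimethoxybenzaldehyde | COc1cc(C=O)cc(OC)c1OC | starting material
5 | (3S)-1-(6-fluoro-2,3,4-trimethoxyphenyl)-3-(3,4,5-trimethoxyphenyl)-3-(trimethylsilyloxy)propan-1-one | COc1cc([C@H](CC(=O)c2c(F)cc(OC)c(OC)c2OC)O[Si](C)(C)C)cc(OC)c1OC | intermediate (not isolated)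
6 | tetrabutylammonium (1S)-3-(6-fluoro-2,3,4-trimethoxyphenyl)-3-oxo-1-(3,4,5-trimethoxyphenyl)propan-1-olate | COc1cc([C@H](CC(=O)c2c(F)cc(OC)c(OC)c2OC)[O-])cc(OC)c1OC.CCCC[N+](CCCC)(CCCC)CCCC | intermediate (not isolated)
7 | (2S)-5,6,7-trimethoxy-2-(3,4,5-trimethoxyphenyl)chroman-4-one | COc1cc([C@@H]2CC(=O)c3c(cc(OC)c(OC)c3OC)O2)cc(OC)c1OC | target

Total step count: 3
Longest linear sequence: 3 steps (1 → 2 → 3 → 7)

**Steps most likely to fail**

1. Step 3. Once the alkoxide is set free it may undergo retro-aldol cleavage or β-elimination faster than it closes onto the electron-rich fluoroarene, and residual fluoride may open ring C of the product reversibly. Either process would lower the enantiomeric purity or divert material to the chalcone. The fallback sets out from 2 and comes back at 7, and it never passes through a β-alkoxy ketone alkoxide. Ketone 2 is formylated with ethyl formate and NaH in THF to 3-(6-fluoro-2,3,4-trimethoxyphenyl)-3-oxopropanal F1 (enol form). Its enolate oxygen displaces the ortho fluoride (K2CO3, DMF, 80 °C) to give 5,6,7-trimethoxy-4H-chromen-4-one F2. Asymmetric 1,4-addition of (3,4,5-trimethoxyphenyl)boronic acid (Pd(OCOCF3)2, t-BuPyOx, NH4PF6, H2O, ClCH2CH2Cl, 60 °C) then installs ring B and C2 to give 7. The ligand enantiomer is the one that leads to the 2S series, expected to be (R)-t-BuPyOx.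

2. Step 1. The Lewis acid may cleave the methyl ether ortho to the new acyl group, or acylation next to fluorine may stall. The fallback sets out from 1 and comes back at 2. Lithiation with n-BuLi in THF at −78 °C at the position flanked by fluorine and methoxy gives (6-fluoro-2,3,4-trimethoxyphenyl)lithium F3. This is kept below −70 °C to prevent loss of LiF and trapped with N-methoxy-N-methylacetamide, giving 2 after NH4Cl work-up.

3. Step 2. The hindered trimethylsilyl enol ether may hydrolyse back to the ketone during isolation, which would lower the aldol conversion. The fallback sets out from 2 (with 4) and comes back at 5, without any enol silane. A direct aldol addition of 2 to 4 under Et2Zn/ProPhenol catalysis (THF, 4 Å molecular sieves, 0 °C) should give (3S)-1-(6-fluoro-2,3,4-trimethoxyphenyl)-3-hydroxy-3-(3,4,5-trimethoxyphenyl)propan-1-one F4. The ligand enantiomer is the one that leads to the S carbinol, expected to be (R,R). Silylation with Me3SiCl and imidazole in CH2Cl2 gives 5, which enters the fluoride stage of step 3 as an isolated compound.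

**Further compounds**

F1 | step 3 | 3-(6-fluoro-2,3,4-trimethoxyphenyl)-3-oxopropanal | O=CCC(=O)c1c(F)cc(OC)c(OC)c1OC
F2 | step 3 | 5,6,7-trimethoxy-4H-chromen-4-one | COc1cc2occc(=O)c2c(OC)c1OC
F3 | step 1 | (6-fluoro-2,3,4-trimethoxyphenyl)lithium | [Li]c1c(F)cc(OC)c(OC)c1OC
F4 | step 2 | (3S)-1-(6-fluoro-2,3,4-trimethoxyphenyl)-3-hydroxy-3-(3,4,5-trimethoxyphenyl)propan-1-one | COc1cc([C@H](CC(=O)c2c(F)cc(OC)c(OC)c2OC)O)cc(OC)c1OC
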